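All runs are simulated with made-up constants, and the scatter is random.

The stirred vessel holds D, G, E and L at constant volume, and the flasks differ in how G or D goes in.

| flask | D | G | E | L | remark | time |
|---|---|---|---|---|---|---|
| alder | 0.29 M | 1.1 equiv | 2.5 equiv | 5.8 mM | run made earlier |  |
| cedar | 0.41 M | 1.1 equiv | 2.5 equiv | 5.8 mM | run made earlier |  |
| larch | 0.64 M | 1.1 equiv | 2.5 equiv | 5.8 mM | run made earlier |  |
| summer | 0.29 M | 1.10 equiv (in portions, 2, over 15 h) | 2.50 equiv | 5.80 mM | first portion at the start, last at 15 h | 25 h |
| midnight | 0.29 M | 1.10 equiv | 2.50 equiv | 5.80 mM | everything together at the start | 25 h |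
| dusk | 0.29 M | 1.10 equiv (fed, over 15 h) | 2.50 equiv | 5.80 mM | all else is in the flask from the start; the feed brings no volume worth counting | 25 h |
| winter | 0.29 M (fed, over 15 h) | 1.10 equiv | 2.50 equiv | 5.80 mM | all else is in the flask from the start; the feed brings no volume worth counting | 25 h |

| run | time / h | Z / % |
|---|---|---|
| alder | 1.33 | 3.9 |
| alder | 2.00 | 7.0 |
| alder | 3.00 | 7.5 |
| alder | 4.00 | 10.0 |
| alder | 6.00 | 13.5 |
| alder | 10.0 | 16.1 |
| alder | 15.0 | 23.4 |
| cedar | 4.00 | 8.1 |
| cedar | 8.00 | 13.6 |
| cedar | 10.0 | 18.1 |
| cedar | 15.0 | 22.2 |
| cedar | 20.0 | 27.5 |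
| cedar | 25.0 | 27.0 |
| larch | 1.33 | 3.9 |
| larch | 4.00 | 8.2 |
| larch | 8.00 | 17.4 |
| larch | 10.0 | 18.3 |
| larch | 15.0 | 23.3 |
| larch | 20.0 | 26.7 |
| larch | 25.0 | 28.7 |

(each reading ± 1 percentage point)

1. which flask leads in amount of Z, in percent of the D charged ("all alike" within 1.5 percentage points) (summer / midnight / dusk / winter / all alike)
2. how much Z is there at the end, in percent of the D charged: summer
3. how much Z is there at the end, in percent of the D charged: midnight
4. how much Z is there at the end, in percent of the D charged: dusk
5. how much Z is there at the end, in percent of the D charged: winter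



Loading is the first setting. At 15.0 h the earlier runs read 23.4 %, 22.2 % and 23.3 % with D charged from 0.29 M to 0.64 M, so by hand loading drops out of the fraction formed, and one rising exponential can serve. Its two ends come from the cedar and larch readings: the mean is 18.2 % at 10.0 h and 27.1 % at 20.0 h. Joined, they read as a rate constant 0.0715 h⁻¹ and a ceiling 35.6 %, both carrying the scatter.

The readings bend towards that ceiling with 1.10 equiv of G charged, and this reckoning assumes that E takes the rest of the D that leaves. The pull of one equivalent of E against one of G, a selectivity factor, is then 0.795. The share of leaving D that reaches Z is G over G plus this factor times E, with G and E held at what stands in the flask.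

In this reckoning a flask with all its D from the start has lost a fraction 65.8 % of D by 15 h, and a further 17.5 % by 25 h. Midnight is reckoned at the ceiling share throughout and comes to 29.7 %.

The way G goes in is the second setting. Summer first holds 0.550 equiv of G, so its reckoned share up to 15 h is 21.7 %, and with the ceiling share after that it comes to 20.5 %. In dusk, by the same exponential, D leaves the early stretch on average at 6.18 h, when 0.453 equiv of G has been fed. That share of 18.6 %, with the ceiling share after 15 h, brings dusk to 18.4 %.

The way D goes in is the third. Winter is reckoned at the ceiling share, but by the same exponential it still holds 30.0 % of its whole D at the end, so it comes to 24.9 %. Midnight leads this reckoning.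

The forecast names midnight first, with 26.5 % for summer, 28.5 % for midnight, 25.5 % for dusk and 19 % for winter, on the ground that “Anything fed late meets dying catalyst”; it stands above this reckoning for summer and dusk, and below it for winter.

The flasks give 20.4 % for summer, 28.9 % for midnight, 18.6 % for dusk and 24.4 % for winter, and midnight leads.

    D ⇌ X (K = 0.150, k = 0.0734 h⁻¹)
    G + X → Z (k = 74.0 L mol⁻¹ h⁻¹)
    E + X → Q (k = 57.9 L mol⁻¹ h⁻¹)
    D + L → J (k = 23.4 L mol⁻¹ h⁻¹)

Midnight ends with 53.1 % as Q. Applied to midnight's Z at the charged G and E, the factor asks for 52.3 % of Q.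

For dusk with E cut to 1.00 equiv, the same reckoning gives 34.0 % of Z. The computed flask gives 34.4 %.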